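**Retrosynthetic overview**
- The target is opened at the central nitrogen (sulfonamide cleavage, then ring closure of the 20-membered ring by N-alkylation); its two Z-enamides come from a Z-selective Horner–Wadsworth–Emmons reaction at a C9b aldehyde and a Suzuki coupling at C8 with a (Z)-3-iodoacrylamide.
- The tricyclic core (tetrahydrodibenzofuranone: C1/C2 = CH2CH2, C3 = C=O, C4 = CH2, C4a = OCH, C9b = quaternary carbon) comes from a (3+3) annulation that forms C1–C2 and C4–C4a: a cyclopropane fused to the 2,3-bond of a benzofuran plus a 2-methoxyallyl (oxyallyl) cation.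
- Enabling feature: C1 and C4a are both bonded to C9b and C4a carries the ring oxygen, so C1–C9b–C4a is a masked cyclopropane whose oxygen-activated C1–C4a bond is a latent 1,3-dipole (nucleophilic CH2, oxocarbenium at C4a); the C2–C3(=O)–C4 unit with two unsubstituted α-carbons is the matching three-carbon ambiphile.
- The fused cyclopropane comes from an enantioselective copper-carbene cyclopropanation (dearomatisation) of 5-bromo-3-(silyloxymethyl)benzofuran, the ester handle being removed afterwards; the benzofuran comes from 5-bromosalicylaldehyde and ethyl diazoacetate.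
- Ring order: benzofuran, cyclopropane (temporary ring), cyclohexanone (key step), macrocycle.

Key step: step 8

Assumption: the target is taken as drawn, i.e. cis-fused (4aR,9bS) with both enamide C=C bonds Z; the mono-sulfonylated diamine hydrochloride and (Z)-3-iodoacrylic acid are taken as commercial.

**Step 1**
Reactants: 1 5-bromo-2-hydroxybenzaldehyde
Product: 3 ethyl 5-bromo-1-benzofuran-3-carboxylate, via hemiacetal 2 (not isolated)
Conditions: ethyl diazoacetate, HBF4·OEt2 (10 mol %), CH2Cl2, rt; then conc. H2SO4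
Reagents that add atoms: ethyl diazoacetate, CCOC(=O)C=[N+]=[N-]
Why: Acid-catalysed addition of the diazoacetate to the aldehyde with 1,2-aryl shift (a Roskamp-type homologation) gives the 2-aryl-3-oxopropanoate, which closes to hemiacetal 2 and is dehydrated to the aromatic benzofuran; no stereocentre is formed.

**Step 2**
Reactants: 3 ethyl 5-bromo-1-benzofuran-3-carboxylate
Product: 4 (5-bromo-1-benzofuran-3-yl)methanol
Conditions: i-Bu2AlH (2.5 equiv), CH2Cl2, −78 to 0 °C; aq. KNaC4H4O6 work-up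
Reagents that add atoms: none
Why: Aluminium hydride reduction of the conjugated ester to the primary alcohol; the aryl bromide and the furan ring are inert at low temperature.

**Step 3**
Reactants: 4 (5-bromo-1-benzofuran-3-yl)methanol
Product: 5 [(5-bromo-1-benzofuran-3-yl)methoxy](tert-butyl)dimethylsilane
Conditions: TBSCl, imidazole, DMF, rt
Reagents that add atoms: tert-butyldimethylsilyl chloride, CC(C)(C)[Si](C)(C)Cl
Why: Imidazole-mediated silyl ether formation removes the O–H bond that would otherwise intercept the copper carbene of step 4.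

**Step 4**
Reactants: 5 [(5-bromo-1-benzofuran-3-yl)methoxy](tert-butyl)dimethylsilane
Product: 6 ethyl (1S,1aR,6bR)-5-bromo-6b-({[tert-butyl(dimethyl)silyl]oxy}methyl)-1a,6b-dihydro-1H-cyclopropa[b][1]benzofuran-1-carboxylate (exo ester)
Conditions: ethyl diazoacetate (slow addition), (CuOTf)2·C6H6 (2 mol %), (S,S)-t-Bu-box (2.4 mol %), CH2Cl2, 0 °C to rt
Reagents that add atoms: ethyl diazoacetate, CCOC(=O)C=[N+]=[N-]
Why: Copper-carbene cyclopropanation of the electron-rich C2=C3 bond of a benzofuran (a dearomatising carbene transfer known for benzofurans, furans and 3-substituted indoles), in which the bis(oxazoline) ligand selects the face of the heteroarene and so sets both ring-fusion stereocentres C1a and C6b (cis by necessity) with the ester exo; the ligand antipode is chosen in a preliminary screen so that the (1aR,6bR) series results.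

**Step 5**
Reactants: 6 ethyl (1S,1aR,6bR)-5-bromo-6b-({[tert-butyl(dimethyl)silyl]oxy}methyl)-1a,6b-dihydro-1H-cyclopropa[b][1]benzofuran-1-carboxylate
Product: 7 (1S,1aR,6bR)-5-bromo-6b-({[tert-butyl(dimethyl)silyl]oxy}methyl)-1a,6b-dihydro-1H-cyclopropa[b][1]benzofuran-1-carboxylic acid
Conditions: LiOH·H2O, THF/MeOH/H2O, 0 °C to rt; then 1 M HCl to pH 4 at 0 °C
Reagents that add atoms: lithium hydroxide, [Li+].[OH-]
Why: Saponification of the ethyl ester, which is only a handle to be removed in step 6; the silyl ether and the aryloxycyclopropane should tolerate cold hydroxide and a mildly acidic work-up.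

**Step 6**
Reactants: 7 (1S,1aR,6bR)-5-bromo-6b-({[tert-butyl(dimethyl)silyl]oxy}methyl)-1a,6b-dihydro-1H-cyclopropa[b][1]benzofuran-1-carboxylic acid
Product: 9 {[(1aR,6bR)-5-bromo-1a,6b-dihydro-1H-cyclopropa[b][1]benzofuran-6b-yl]methoxy}(tert-butyl)dimethylsilane, via Barton ester 8 (not isolated)
Conditions: 1-hydroxypyridine-2(1H)-thione, DCC, DMAP (cat.), CH2Cl2, 0 °C to rt, dark; then t-BuSH, hν (tungsten lamp), rt
Reagents that add atoms: none
Why: Barton reductive decarboxylation: thiohydroxamate ester 8 fragments under visible light to a cyclopropyl radical, which does not ring-open and abstracts hydrogen from the thiol, so C1 becomes CH2 while the two ring-fusion stereocentres are untouched.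

**Step 7**
Reactants: 10 1-bromo-2,2-dimethoxypropane
Product: 11 3-bromo-2-methoxyprop-1-ene (2-methoxyallyl bromide)
Conditions: i-Pr2NEt·TsOH (cat.), neat, 150–190 °C, MeOH distilled off; fractional distillation
Reagents that add atoms: none
Why: Acid-catalysed thermal elimination of methanol from the ketal gives the enol ether, driven by removal of methanol.

**Step 8**
Reactants: 9 {[(1aR,6bR)-5-bromo-1a,6b-dihydro-1H-cyclopropa[b][1]benzofuran-6b-yl]methoxy}(tert-butyl)dimethylsilane; 11 3-bromo-2-methoxyprop-1-ene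
Product: 14 (4aR,9bR)-8-bromo-9b-({[tert-butyl(dimethyl)silyl]oxy}methyl)-1,2,4a,9b-tetrahydrodibenzo[b,d]furan-3(4H)-one, via oxocarbenium triflate 12 (not isolated), via methyl enol ether 13 (not isolated)
Conditions: 11 (1.5 equiv), AgOTf (1.6 equiv), 2,6-di-tert-butyl-4-methylpyridine, 4 Å MS, CH2Cl2, −78 to −30 °C; then 1 M HCl, THF, 0 °C; NaHCO3 work-up
Reagents that add atoms: water, O
Why: Proposed new method: silver-assisted ionisation of 11 gives the 2-methoxyallyl cation, which is attacked at the unhindered CH2 corner by the oxygen-activated C1–C1a σ-bond of cyclopropane 9 (a homo-enol ether), so that the C1–C2 bond forms as the strained ring opens to 2-oxocarbenium ion 12 carrying a tethered methyl enol ether, which closes onto C4a to give enol ether 13, hydrolysed on work-up to ketone 14. The closest known reaction types are the electrophile-induced opening of alkoxy-fused cyclopropanes (1,2-cyclopropanated glycals with iodonium, mercury or platinum electrophiles) to C2-branched oxocarbenium ions, the (3+2) and (4+3) annulations of 2-alkoxyallyl and oxyallyl cations with π-nucleophiles, and the strain-release (3+3) annulations of bicyclobutane σ-bonds with 1,3-dipoles. The six-membered ring is closed by a 6-(enolendo)-exo-trig Mukaiyama/Prins-type attack of the enol ether on the oxocarbenium carbon. C9b is carried over unchanged from C6b of 9, and the new stereocentre C4a is set by the three-atom tether, which can reach the planar oxocarbenium carbon only from the face that bears C1, so only the cis-fused ring system can form. The step needs cleavage of the C1–C1a bond (not C1–C6b or C1a–C6b) and attack by the σ-bond rather than by the arene: the ring-oxygen lone pair makes C1a the best cation site, the CH2OSi group inductively disfavours a cation at C6b, C1 is the only unhindered corner, the bromine deactivates the arene, and the hindered pyridine removes acid that would otherwise protonate the cyclopropane.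

**Step 9**
Reactants: 14 (4aR,9bR)-8-bromo-9b-({[tert-butyl(dimethyl)silyl]oxy}methyl)-1,2,4a,9b-tetrahydrodibenzo[b,d]furan-3(4H)-one
Product: 15 (4aR,9bR)-8-bromo-9b-(hydroxymethyl)-1,2,4a,9b-tetrahydrodibenzo[b,d]furan-3(4H)-one
Conditions: HF·pyridine, pyridine/THF, 0 °C to rt
Reagents that add atoms: none
Why: Fluoride-mediated cleavage of the primary silyl ether (Si–F bond formation); ketone, aryl bromide and ring fusion are unaffected under these buffered conditions.

**Step 10**
Reactants: 15 (4aR,9bR)-8-bromo-9b-(hydroxymethyl)-1,2,4a,9b-tetrahydrodibenzo[b,d]furan-3(4H)-one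
Product: 16 (4aR,9bS)-8-bromo-3-oxo-1,2,3,4,4a,9b-hexahydrodibenzo[b,d]furan-9b-carbaldehyde
Conditions: Dess–Martin periodinane, CH2Cl2, rt
Reagents that add atoms: none
Why: Dess–Martin oxidation of the neopentyl primary alcohol to the aldehyde, which has no α-hydrogen and so can neither epimerise nor eliminate the β-aryloxy group.

**Step 11**
Reactants: 17 4-chlorobutan-1-amine hydrochloride
Product: 18 2-bromo-N-(4-chlorobutyl)acetamide
Conditions: bromoacetyl bromide, Et3N (2.1 equiv), CH2Cl2, −40 to 0 °C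
Reagents that add atoms: bromoacetyl bromide, BrCC(Br)=O
Why: Schotten–Baumann-type N-acylation of the amine as it is liberated, which is faster than cyclisation of free 4-chlorobutylamine.

**Step 12**
Reactants: 18 2-bromo-N-(4-chlorobutyl)acetamide
Product: 19 diphenyl {2-[(4-chlorobutyl)amino]-2-oxoethyl}phosphonate
Conditions: diphenyl phosphite, Et3N, CH2Cl2, 0 °C to rt
Reagents that add atoms: diphenyl phosphite, O=[PH](Oc1ccccc1)Oc1ccccc1
Why: Michaelis–Becker reaction: the phosphite anion displaces the activated α-bromide, not the unactivated primary chloride, to give the diaryl phosphonoacetamide needed for Z-selective olefination.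

**Step 13**
Reactants: 16 (4aR,9bS)-8-bromo-3-oxo-1,2,3,4,4a,9b-hexahydrodibenzo[b,d]furan-9b-carbaldehyde; 19 diphenyl {2-[(4-chlorobutyl)amino]-2-oxoethyl}phosphonate
Product: 20 (2Z)-3-[(4aR,9bS)-8-bromo-3-oxo-2,3,4,4a-tetrahydrodibenzo[b,d]furan-9b(1H)-yl]-N-(4-chlorobutyl)prop-2-enamide
Conditions: 19 (1.3 equiv), t-BuOK (1.25 equiv), THF, −78 °C; then 16, −78 to −20 °C
Reagents that add atoms: none
Why: Ando-type Horner–Wadsworth–Emmons olefination, in which the electron-poor diphenyl phosphonate makes oxaphosphetane collapse fast so that the kinetic adduct gives the Z-enamide; the aldehyde should react before the ketone at low temperature and C9b cannot epimerise.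

**Step 14**
Reactants: 21 N-(3-aminopropyl)-2-nitrobenzenesulfonamide hydrochloride; 22 (2Z)-3-iodoprop-2-enoic acid
Product: 23 (2Z)-3-iodo-N-(3-{[(2-nitrophenyl)sulfonyl]amino}propyl)prop-2-enamide
Conditions: EDC·HCl, HOBt (cat.), i-Pr2NEt, CH2Cl2, 0 °C to rt
Reagents that add atoms: none
Why: Carbodiimide/HOBt amide coupling of the primary amine with the pre-activated acid, which is expected to be faster than addition–elimination at the β-iodide and so to keep the Z geometry.

**Step 15**
Reactants: 20 (2Z)-3-[(4aR,9bS)-8-bromo-3-oxo-2,3,4,4a-tetrahydrodibenzo[b,d]furan-9b(1H)-yl]-N-(4-chlorobutyl)prop-2-enamide; 23 (2Z)-3-iodo-N-(3-{[(2-nitrophenyl)sulfonyl]amino}propyl)prop-2-enamide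
Product: 25 (2Z)-N-(4-chlorobutyl)-3-[(4aR,9bS)-8-{(1Z)-3-[(3-{[(2-nitrophenyl)sulfonyl]amino}propyl)amino]-3-oxoprop-1-en-1-yl}-3-oxo-2,3,4,4a-tetrahydrodibenzo[b,d]furan-9b(1H)-yl]prop-2-enamide, via pinacol boronate 24 (not isolated)
Conditions: B2pin2 (1.1 equiv), Pd(dppf)Cl2 (5 mol %), KOAc, 1,4-dioxane, 80 °C; then 23, aq. K3PO4, 50 °C
Reagents that add atoms: none
Why: Miyaura borylation of the aryl bromide followed in the same flask by Suzuki–Miyaura coupling with the (Z)-vinyl iodide, which proceeds with retention of alkene geometry; alkyl chloride, sulfonamide and ketone are inert to the palladium catalyst.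

**Step 16**
Reactants: 25 (2Z)-N-(4-chlorobutyl)-3-[(4aR,9bS)-8-{(1Z)-3-[(3-{[(2-nitrophenyl)sulfonyl]amino}propyl)amino]-3-oxoprop-1-en-1-yl}-3-oxo-2,3,4,4a-tetrahydrodibenzo[b,d]furan-9b(1H)-yl]prop-2-enamide
Product: 26 the target macrocycle carrying a 2-nitrophenylsulfonyl group on its central nitrogen, (4aR,9bS), both enamides Z
Conditions: Cs2CO3, n-Bu4NI (cat.), MeCN, 60 °C, 1 mM (slow addition)
Reagents that add atoms: none
Why: Intramolecular Fukuyama N-alkylation: the caesium salt of the acidic sulfonamide displaces the primary chloride (iodide catalysis) under high dilution to close the 20-membered ring, while the far less acidic secondary amides stay protonated.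

**Step 17**
Reactants: 26 the N-(2-nitrophenylsulfonyl) macrocycle
Product: 27 CNP0415009.2 (target)
Conditions: PhSH, K2CO3, MeCN, rt
Reagents that add atoms: none
Why: Fukuyama deprotection: thiolate adds to the 2-nitrophenyl ring (Meisenheimer complex) and releases the secondary amine with loss of sulfur dioxide; the β-substituted enamides are poor Michael acceptors, and the reaction is kept short at room temperature to avoid thiol-mediated Z to E isomerisation.

**Compound list**
1 | 5-bromo-2-hydroxybenzaldehyde | O=Cc1cc(Br)ccc1O | starting material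
2 | ethyl 5-bromo-2-hydroxy-2,3-dihydro-1-benzofuran-3-carboxylate (hemiacetal, diastereomer mixture) | CCOC(=O)C1C(O)Oc2ccc(Br)cc12 | intermediate
3 | ethyl 5-bromo-1-benzofuran-3-carboxylate | CCOC(=O)c1coc2ccc(Br)cc12 | intermediate
4 | (5-bromo-1-benzofuran-3-yl)methanol | OCc1coc2ccc(Br)cc12 | intermediate
5 | [(5-bromo-1-benzofuran-3-yl)methoxy](tert-butyl)dimethylsilane | CC(C)(C)[Si](C)(C)OCc1coc2ccc(Br)cc12 | intermediate
6 | ethyl (1S,1aR,6bR)-5-bromo-6b-({[tert-butyl(dimethyl)silyl]oxy}methyl)-1a,6b-dihydro-1H-cyclopropa[b][1]benzofuran-1-carboxylate | CCOC(=O)[C@H]1[C@]2(CO[Si](C)(C)C(C)(C)C)c3cc(Br)ccc3O[C@@H]21 | intermediate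
7 | (1S,1aR,6bR)-5-bromo-6b-({[tert-butyl(dimethyl)silyl]oxy}methyl)-1a,6b-dihydro-1H-cyclopropa[b][1]benzofuran-1-carboxylic acid | OC(=O)[C@H]1[C@]2(CO[Si](C)(C)C(C)(C)C)c3cc(Br)ccc3O[C@@H]21 | intermediate
8 | 2-thioxopyridin-1(2H)-yl (1S,1aR,6bR)-5-bromo-6b-({[tert-butyl(dimethyl)silyl]oxy}methyl)-1a,6b-dihydro-1H-cyclopropa[b][1]benzofuran-1-carboxylate (Barton ester) | S=C1C=CC=CN1OC(=O)[C@H]1[C@]2(CO[Si](C)(C)C(C)(C)C)c3cc(Br)ccc3O[C@@H]21 | intermediate
9 | {[(1aR,6bR)-5-bromo-1a,6b-dihydro-1H-cyclopropa[b][1]benzofuran-6b-yl]methoxy}(tert-butyl)dimethylsilane | C1[C@]2(CO[Si](C)(C)C(C)(C)C)c3cc(Br)ccc3O[C@@H]21 | intermediate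
10 | 1-bromo-2,2-dimethoxypropane | COC(C)(CBr)OC | starting material
11 | 3-bromo-2-methoxyprop-1-ene | COC(=C)CBr | intermediate
12 | (3R)-5-bromo-3-({[tert-butyl(dimethyl)silyl]oxy}methyl)-3-(3-methoxybut-3-en-1-yl)-3H-1-benzofuran-1-ium trifluoromethanesulfonate | C=C(OC)CC[C@]1(CO[Si](C)(C)C(C)(C)C)c2cc(Br)ccc2[O+]=C1.[O-]S(=O)(=O)C(F)(F)F | intermediate
13 | (4aR,9bR)-8-bromo-9b-({[tert-butyl(dimethyl)silyl]oxy}methyl)-3-methoxy-1,4,4a,9b-tetrahydrodibenzo[b,d]furan (or its 3,4-ene isomer) | COC1=CC[C@]2(CO[Si](C)(C)C(C)(C)C)c3cc(Br)ccc3O[C@@H]2C1 | intermediate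
14 | (4aR,9bR)-8-bromo-9b-({[tert-butyl(dimethyl)silyl]oxy}methyl)-1,2,4a,9b-tetrahydrodibenzo[b,d]furan-3(4H)-one | O=C1CC[C@]2(CO[Si](C)(C)C(C)(C)C)c3cc(Br)ccc3O[C@@H]2C1 | intermediate
15 | (4aR,9bR)-8-bromo-9b-(hydroxymethyl)-1,2,4a,9b-tetrahydrodibenzo[b,d]furan-3(4H)-one | O=C1CC[C@]2(CO)c3cc(Br)ccc3O[C@@H]2C1 | intermediate
16 | (4aR,9bS)-8-bromo-3-oxo-1,2,3,4,4a,9b-hexahydrodibenzo[b,d]furan-9b-carbaldehyde | O=C1CC[C@]2(C=O)c3cc(Br)ccc3O[C@@H]2C1 | intermediate
17 | 4-chlorobutan-1-amine hydrochloride | Cl.NCCCCCl | starting material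
18 | 2-bromo-N-(4-chlorobutyl)acetamide | O=C(CBr)NCCCCCl | intermediate
19 | diphenyl {2-[(4-chlorobutyl)amino]-2-oxoethyl}phosphonate | O=C(CP(=O)(Oc1ccccc1)Oc1ccccc1)NCCCCCl | intermediate
20 | (2Z)-3-[(4aR,9bS)-8-bromo-3-oxo-2,3,4,4a-tetrahydrodibenzo[b,d]furan-9b(1H)-yl]-N-(4-chlorobutyl)prop-2-enamide | O=C1CC[C@]2(/C=C\C(=O)NCCCCCl)c3cc(Br)ccc3O[C@@H]2C1 | intermediate
21 | N-(3-aminopropyl)-2-nitrobenzenesulfonamide hydrochloride | Cl.NCCCNS(=O)(=O)c1ccccc1[N+](=O)[O-] | starting material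
22 | (2Z)-3-iodoprop-2-enoic acid | OC(=O)/C=C\I | starting material
23 | (2Z)-3-iodo-N-(3-{[(2-nitrophenyl)sulfonyl]amino}propyl)prop-2-enamide | O=C(/C=C\I)NCCCNS(=O)(=O)c1ccccc1[N+](=O)[O-] | intermediate
24 | (2Z)-N-(4-chlorobutyl)-3-[(4aR,9bS)-3-oxo-8-(4,4,5,5-tetramethyl-1,3,2-dioxaborolan-2-yl)-2,3,4,4a-tetrahydrodibenzo[b,d]furan-9b(1H)-yl]prop-2-enamide | O=C1CC[C@]2(/C=C\C(=O)NCCCCCl)c3cc(B4OC(C)(C)C(C)(C)O4)ccc3O[C@@H]2C1 | intermediate
25 | (2Z)-N-(4-chlorobutyl)-3-[(4aR,9bS)-8-{(1Z)-3-[(3-{[(2-nitrophenyl)sulfonyl]amino}propyl)amino]-3-oxoprop-1-en-1-yl}-3-oxo-2,3,4,4a-tetrahydrodibenzo[b,d]furan-9b(1H)-yl]prop-2-enamide | O=C1CC[C@]2(/C=C\C(=O)NCCCCCl)c3cc(/C=C\C(=O)NCCCNS(=O)(=O)c4ccccc4[N+](=O)[O-])ccc3O[C@@H]2C1 | intermediate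
26 | target macrocycle with a 2-nitrophenylsulfonyl group on the central nitrogen, (4aR,9bS), both enamides Z | O=C1CC[C@]23/C=C\C(=O)NCCCCN(S(=O)(=O)c5ccccc5[N+](=O)[O-])CCCNC(=O)/C=C\c4ccc(c2c4)O[C@@H]3C1 | intermediate
27 | CNP0415009.2, (4aR,9bS), both enamides Z | O=C1CC[C@]23/C=C\C(=O)NCCCCNCCCNC(=O)/C=C\c4ccc(c2c4)O[C@@H]3C1 | target

**Step count**
Total: 17 steps. Longest linear sequence: 13 steps (steps 1–6, 8–10, 13, 15–17).

**Steps most likely to fail**

Step 8 (proposed new method). The cyclopropane σ-bond may be too weak a nucleophile, so that the allyl cation is consumed by Friedel–Crafts alkylation of the bromoarene or by self-condensation, or ring opening may take the benzylic course. The fallback uses known chemistry, sets out from 9 and comes back at 14. Iodonium-induced opening of the alkoxycyclopropane with N-iodosuccinimide in methanol/CH2Cl2 at 0 °C (as known for cyclopropanated glycals) should give (3S)-5-bromo-3-({[tert-butyl(dimethyl)silyl]oxy}methyl)-3-(iodomethyl)-2-methoxy-2,3-dihydro-1-benzofuran F1 as a mixture at the acetal carbon. Keck radical allylation of the neopentyl iodide (Bu3SnCH2CH=CH2, AIBN, benzene, 80 °C) should give (3R)-5-bromo-3-(but-3-en-1-yl)-3-({[tert-butyl(dimethyl)silyl]oxy}methyl)-2-methoxy-2,3-dihydro-1-benzofuran F2. Prins cyclisation of the derived oxocarbenium ion onto the terminal alkene (CF3CO2H, CH2Cl2, 0 °C; then K2CO3, MeOH) should give the cis-fused (4aR,9bR)-8-bromo-9b-({[tert-butyl(dimethyl)silyl]oxy}methyl)-1,2,3,4,4a,9b-hexahydrodibenzo[b,d]furan-3-ol F3 as carbinol epimers, and Dess–Martin oxidation then gives 14.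

Step 13. Z-selectivity may erode, addition to the α-quaternary aldehyde may be sluggish, or the amide N–H may be deprotonated in competition. The fallback sets out from 16 and comes back at 20. Still–Gennari olefination with methyl bis(2,2,2-trifluoroethyl)phosphonoacetate (KN(SiMe3)2, 18-crown-6, THF, −78 °C) should give methyl (2Z)-3-[(4aR,9bS)-8-bromo-3-oxo-2,3,4,4a-tetrahydrodibenzo[b,d]furan-9b(1H)-yl]prop-2-enoate F4. Saponification (LiOH, THF/H2O, 0 °C) should give (2Z)-3-[(4aR,9bS)-8-bromo-3-oxo-2,3,4,4a-tetrahydrodibenzo[b,d]furan-9b(1H)-yl]prop-2-enoic acid F5, and EDC/HOBt coupling with 17 gives 20.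

Step 16. Intermolecular alkylation (oligomerisation) may outrun ring closure, or the chlorobutyl amide may cyclise onto its own nitrogen. The fallback closes the ring by C=C bond formation instead; it sets out from 15 and comes back at 26. Miyaura borylation and Suzuki coupling of 15 with 23 (conditions of step 15) should give (2Z)-3-[(4aR,9bR)-9b-(hydroxymethyl)-3-oxo-1,2,3,4,4a,9b-hexahydrodibenzo[b,d]furan-8-yl]-N-(3-{[(2-nitrophenyl)sulfonyl]amino}propyl)prop-2-enamide F6. Intermolecular N-alkylation of its sulfonamide with chloride 19 (Cs2CO3, n-Bu4NI, DMF, 50 °C) should give diphenyl [2-({4-[(3-{[(2Z)-3-[(4aR,9bR)-9b-(hydroxymethyl)-3-oxo-1,2,3,4,4a,9b-hexahydrodibenzo[b,d]furan-8-yl]prop-2-enoyl]amino}propyl)(2-nitrophenylsulfonyl)amino]butyl}amino)-2-oxoethyl]phosphonate F7. Dess–Martin oxidation should give the corresponding (4aR,9bS)-9b-carbaldehyde F8, and an intramolecular Ando-type Horner–Wadsworth–Emmons reaction under high dilution (NaH, THF, 0 °C) closes the macrocycle at the Z-enamide to give 26.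

**Further compounds**
F1 | step 8 | (3S)-5-bromo-3-({[tert-butyl(dimethyl)silyl]oxy}methyl)-3-(iodomethyl)-2-methoxy-2,3-dihydro-1-benzofuran | IC[C@]1(CO[Si](C)(C)C(C)(C)C)c2cc(Br)ccc2OC1OC
F2 | step 8 | (3R)-5-bromo-3-(but-3-en-1-yl)-3-({[tert-butyl(dimethyl)silyl]oxy}methyl)-2-methoxy-2,3-dihydro-1-benzofuran | C=CCC[C@]1(CO[Si](C)(C)C(C)(C)C)c2cc(Br)ccc2OC1OC
F3 | step 8 | (4aR,9bR)-8-bromo-9b-({[tert-butyl(dimethyl)silyl]oxy}methyl)-1,2,3,4,4a,9b-hexahydrodibenzo[b,d]furan-3-ol | OC1CC[C@]2(CO[Si](C)(C)C(C)(C)C)c3cc(Br)ccc3O[C@@H]2C1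
F4 | step 13 | methyl (2Z)-3-[(4aR,9bS)-8-bromo-3-oxo-2,3,4,4a-tetrahydrodibenzo[b,d]furan-9b(1H)-yl]prop-2-enoate | O=C1CC[C@]2(/C=C\C(=O)OC)c3cc(Br)ccc3O[C@@H]2C1
F5 | step 13 | (2Z)-3-[(4aR,9bS)-8-bromo-3-oxo-2,3,4,4a-tetrahydrodibenzo[b,d]furan-9b(1H)-yl]prop-2-enoic acid | O=C1CC[C@]2(/C=C\C(=O)O)c3cc(Br)ccc3O[C@@H]2C1
F6 | step 16 | (2Z)-3-[(4aR,9bR)-9b-(hydroxymethyl)-3-oxo-1,2,3,4,4a,9b-hexahydrodibenzo[b,d]furan-8-yl]-N-(3-{[(2-nitrophenyl)sulfonyl]amino}propyl)prop-2-enamide | O=C1CC[C@]2(CO)c3cc(/C=C\C(=O)NCCCNS(=O)(=O)c4ccccc4[N+](=O)[O-])ccc3O[C@@H]2C1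
F7 | step 16 | diphenyl [2-({4-[(3-{[(2Z)-3-[(4aR,9bR)-9b-(hydroxymethyl)-3-oxo-1,2,3,4,4a,9b-hexahydrodibenzo[b,d]furan-8-yl]prop-2-enoyl]amino}propyl)(2-nitrophenylsulfonyl)amino]butyl}amino)-2-oxoethyl]phosphonate | O=C1CC[C@]2(CO)c3cc(/C=C\C(=O)NCCCN(CCCCNC(=O)CP(=O)(Oc4ccccc4)Oc4ccccc4)S(=O)(=O)c4ccccc4[N+](=O)[O-])ccc3O[C@@H]2C1
F8 | step 16 | diphenyl [2-({4-[(3-{[(2Z)-3-[(4aR,9bS)-9b-formyl-3-oxo-1,2,3,4,4a,9b-hexahydrodibenzo[b,d]furan-8-yl]prop-2-enoyl]amino}propyl)(2-nitrophenylsulfonyl)amino]butyl}amino)-2-oxoethyl]phosphonate | O=C1CC[C@]2(C=O)c3cc(/C=C\C(=O)NCCCN(CCCCNC(=O)CP(=O)(Oc4ccccc4)Oc4ccccc4)S(=O)(=O)c4ccccc4[N+](=O)[O-])ccc3O[C@@H]2C1
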